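## The problem

Broussoflavonol D (25) is a flavonol (rings A and C) whose aryl ring B is fused to a 2,2-dimethyl-2H-pyran (ring D) and is substituted on every carbon except C6'. It has no stereocentre; the only stereochemical element met on the way is the geometry of an enol ether, so the difficulties are regiochemistry and functional-group tolerance. Three isoprenoid units must be placed without ambiguity: the 2-methylbut-3-en-2-yl (tert-allyl) group on C8 between O1 and O7, the prenyl group on C2', and the pyran carbons on C3' and O4'. C6 and C8 of a 5,7-dioxygenated flavone are both flanked by two oxygens, so a late C-alkylation or sigmatropic shift on ring A would have to choose between them without help from the substrate. The prenyl alkene, the chromene alkene, the tert-allyl group (next to the 7-OH and on a carbon open to ipso protonation) and four phenolic hydroxyls rule out strong Brønsted or Lewis acids, hydrogenation and electrophilic oxidants late in the route. The feature that opens the molecule is C4a: it is ortho to O1 and O5 and para to O7, the most nucleophilic kind of carbon in ring A, so the C4–C4a bond can be made by electrophilic acylation from an aryloxyacrylic acid. If the C8 substituent is already in place, the aryloxy ring of that acid has only one free ortho carbon, and the closure of ring C has no choice of site.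

## Retrosynthesis

**Protecting groups (25 from 24).** The last operation cuts three O–CH2 acetal bonds: the methoxymethyl (MOM) ethers on O5, O7 and O5' of 24. MOM is preferred because allyl ethers would rearrange in the two thermal Claisen steps, benzyl ethers would need hydrogenolysis, methyl ethers would need hard Lewis acids, and silyl ethers would not survive the carbonate and hydroxide steps. 24 differs from 25 only in these acetals. The forward reaction must be an acetal exchange mild enough to leave the tert-allyl, prenyl and chromene groups alone.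

**C3–O bond (24 from 21).** The 3-hydroxyl is removed next, leaving flavone 21. Carrying this oxygen through the ring closure would require a tetrasubstituted 2-alkoxy-3-aryloxyacrylic acid, which is harder to assemble and to control in geometry. Electrophilic epoxidation of the C2–C3 bond is excluded by three more electron-rich alkenes. What remains is deprotonation at C3, boron trapping and oxidation, which asks that C3–H be the kinetically most acidic C–H of 21.

**C4–C4a bond (21 from 19), the key disconnection.** Ring C is opened between the carbonyl carbon and C4a, giving the (Z)-3-aryloxy-3-arylacrylic acid 19, closed forward through its mixed anhydride 20. The neighbouring cuts, O1–C2 or O1–C8a, both need a ring A that already carries an acyl group or a leaving group; this cut needs only a phenol. A symmetrical 3,5-dioxygenated aryloxy ring would offer two equivalent ortho carbons, but it would postpone the C8 substituent to a rearrangement on the finished flavone, where C6 and C8 compete and the whole molecule must be heated. The aryloxy ring of 19 therefore already carries the tert-allyl group: one ortho carbon is blocked, the other becomes C4a, and the blocked carbon becomes C8 by construction. The forward reaction must acylate under conditions that spare MOM ethers and alkenes.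

**O1–C2 bond (19 from 18, and 18 from 11 and 17).** Acid 19 comes from its methyl ester 18, and 18 is cut at the enol ether C–O bond into ynoate 11 and phenol 17. This splits the molecule into two halves of similar size, each carrying its own isoprenoid groups. The forward reaction is a conjugate addition of a hindered phenoxide, and it must proceed by anti addition so that the aryloxy and carboxyl groups end up cis.

**C8–CMe2 bond (17 from 15, 13, 12 and 14).** Phenol 17 is the Claisen product of prenyl ether 15. Ether 15 is mirror-symmetric, so its two ortho carbons are the same and the shift can give one product only. The oxygen set free by the shift is the one needed as O1. Ether 15 comes from bis-MOM phenol 13 and prenyl bromide 14, and 13 from phloroglucinol 12.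

**C3 and C4 carbons (11 from 9, and 9 from 8).** The ester carbon of 11 (later C4) is attached by carboxylation of the terminal alkyne 9. The alkyne carbon that becomes C3 comes from one-carbon homologation of aldehyde 8. Both are standard operations on a non-enolisable aryl aldehyde.

**Prenyl C–C bond (8 from 6 and 7).** The prenyl group is cut from the ring carbon, giving bromide 6 and prenylstannane 7. The bromine is bought with the starting material, so its position is never in question. The coupling must transfer the prenyl group through its primary carbon.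

**Ring D (6 from 4, 3, 1 and 2).** The pyran is cut at O–CMe2 and at the aryl–CH bond, giving aryl propargyl ether 4. The Claisen shift can only go to the one free ortho carbon, because the other bears the MOM ether. Ether 4 comes from 2-bromo-4,5-dihydroxybenzaldehyde 1 and propargylic chloride 2 through monoether 3. The two phenols of 1 are told apart by acidity: the one para to the formyl group reacts first.

## Roads not taken

**Alternative 1:** Ring A is built instead of bought. A Danheiser benzannulation of 3-(prop-2-enyloxy)cyclobut-2-en-1-one A1 with (3,3-dimethylpent-4-en-1-ynyloxy)tri(propan-2-yl)silane A2 would form the bonds that become C8–C8a, C6–C7 and C4a–C8a. The sequence is 4π opening of A1 to a vinylketene, [2+2] addition to A2, 4π opening, 6π closure and tautomerisation. The product is 2-(2-methylbut-3-en-2-yl)-5-(prop-2-enyloxy)-3-[tri(propan-2-yl)silyloxy]phenol A3.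
- Merits: the tert-allyl group enters on the alkyne and sits on the future C8 by construction, the future O1 is a free phenol, and O5 and O7 are differentiated. There is no statistical protection and no hot Claisen step.
- Weak points: an aromatic ring that is a bulk chemical is assembled from two components that each need several steps (a siloxyalkyne with a quaternary propargylic carbon, an alkoxycyclobutenone). The benzannulation must tolerate a bulky alkyne substituent. The differentiation of O5 and O7 is not needed, since both end as free hydroxyls. A3 is only a ring A fragment; ring C must still be closed, most naturally as in the chosen plan.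
- Comparison: A3 plays the role of phenol 17. This road is better in regiochemical certainty and in avoiding the statistical step 7 and the thermal step 9. The chosen plan sets against it three steps from phloroglucinol, a symmetric Claisen substrate with only one possible product, and uniform MOM protection removed in one operation.

**Alternative 2:** Ring D is closed last. The complete flavonol 3,5,7-tris(methoxymethoxy)-2-[5-(methoxymethoxy)-4-(2-methylbut-3-yn-2-yloxy)-2-(3-methylbut-2-enyl)phenyl]-8-(2-methylbut-3-en-2-yl)chromen-4-one A4 would be heated in xylene at about 140 °C. A [3,3] shift forms the C3'–CH bond and oxa-6π closure forms O4'–CMe2, giving tetra-MOM broussoflavonol D A5.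
- Merits: the chromene alkene never meets palladium, organolithiums, anhydride activation or peroxide. The regiochemistry is forced because C5' is oxygenated. The step needs no reagent.
- Weak points: A4 is a complete flavonol with a 4'-oxygen differentiated from the 5'-oxygen, so the C8 tert-allyl group, ring C, the 3-oxygen and the 2'-prenyl group must all be in place beforehand by other chemistry. The key step solves only the easiest ring. It exposes the most valuable intermediate to prolonged heating, and one more MOM group must then be cleaved by acid.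
- Comparison: the chosen plan uses the same pericyclic cascade in step 3 on a simple benzaldehyde. This road is better in that the chromene is exposed to no further steps. The chosen plan sets against it that a 2,2-dimethylchromene is inert to the bases used, that the two acidic steps are buffered or mild, and that its key step makes a ring-C bond that has to be made in any case.

**Alternative 3:** Ring C is closed at O1–C8a. The enolate of 1-[2-fluoro-6-(methoxymethoxy)-4-(3-methylbut-2-enyloxy)phenyl]-2-(methoxymethoxy)-3-[8-(methoxymethoxy)-2,2-dimethyl-5-(3-methylbut-2-enyl)-2H-chromen-6-yl]propane-1,3-dione A6 would displace fluoride with K2CO3 in DMF. The product is 3,5-bis(methoxymethoxy)-2-[8-(methoxymethoxy)-2,2-dimethyl-5-(3-methylbut-2-enyl)-2H-chromen-6-yl]-7-(3-methylbut-2-enyloxy)chromen-4-one A7.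
- Merits: the 3-oxygen is carried in the diketone, so no late C–H oxidation is needed. The closure is purely basic. Its site is fixed by the fluorine.
- Weak points: the carbon bearing fluorine sits on a ring with two alkoxy donors and is activated by one acyl group that is itself part of an enolate, so the substitution should be slow and need heat. A fluorinated phloroglucinol derivative must be made in several steps. A7 has hydrogen on C8 and a 7-O-prenyl ether, so the tert-allyl group would have to come from a Claisen shift on the flavone, where C6 and C8 are both ortho to O7.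
- Comparison: this road is better in the origin of the 3-oxygen and in an acid-free ring closure. The chosen plan sets against it a ring A from phloroglucinol without fluorine, a C8 substituent fixed before ring closure, and only two steps after the closure.

Key step: step 12

Remark: 25 is achiral. The transient dienone 16 and the fallback compounds F2 and F6 are racemic and are written without configuration; the enol ether of 18, 19 and 20 is Z throughout.

## Route

Step 1
Reactants: 1 2-bromo-4,5-dihydroxybenzaldehyde; 2 3-chloro-3-methylbut-1-yne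
Product: 3 2-bromo-5-hydroxy-4-[(2-methylbut-3-yn-2-yl)oxy]benzaldehyde
Conditions: DBU (1.1 equiv), CuCl2 (cat.), MeCN, 0 °C, argon
Reagents that add atoms: none
Why: Copper-catalysed propargylic etherification of a tertiary propargylic chloride; the 4-OH is para to the formyl group and the more acidic phenol, so one equivalent of base should give its phenoxide selectively and leave the 5-OH free, as in the usual para-selective monoalkylation of 3,4-dihydroxybenzaldehydes.

Step 2
Reactants: 3 2-bromo-5-hydroxy-4-[(2-methylbut-3-yn-2-yl)oxy]benzaldehyde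
Product: 4 2-bromo-5-(methoxymethoxy)-4-[(2-methylbut-3-yn-2-yl)oxy]benzaldehyde
Conditions: MOMCl, i-Pr2NEt, CH2Cl2, 0 °C to rt
Reagents that add atoms: chloromethyl methyl ether, COCCl
Why: Standard MOM etherification of a phenol; the acetal blocks the second ortho position of the propargyl ether and should survive heat, carbonate, hydroxide and organolithium bases until the last step.

Step 3
Reactants: 4 2-bromo-5-(methoxymethoxy)-4-[(2-methylbut-3-yn-2-yl)oxy]benzaldehyde
Product: 6 5-bromo-8-(methoxymethoxy)-2,2-dimethyl-2H-chromene-6-carbaldehyde, via allenyl phenol 5 (not isolated)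
Conditions: PhNEt2, 180 °C
Reagents that add atoms: none
Why: Aromatic propargyl Claisen rearrangement; the [3,3] shift can only reach the ortho carbon next to bromine because the other ortho carbon bears the MOM ether, and the allenyl phenol 5 then undergoes a [1,5]-hydrogen shift and oxa-6π electrocyclisation to the 2,2-dimethylchromene.

Step 4
Reactants: 6 5-bromo-8-(methoxymethoxy)-2,2-dimethyl-2H-chromene-6-carbaldehyde; 7 tributyl(3-methylbut-2-enyl)stannane
Product: 8 8-(methoxymethoxy)-2,2-dimethyl-5-(3-methylbut-2-enyl)-2H-chromene-6-carbaldehyde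
Conditions: Pd(PPh3)4 (cat.), DMF, 90 °C
Reagents that add atoms: none
Why: Stille coupling; oxidative addition of the zerovalent palladium complex is helped by the ortho formyl group, and the prenylpalladium intermediates equilibrate so that reductive elimination at the primary terminus should give the linear prenyl arene.

Step 5
Reactants: 8 8-(methoxymethoxy)-2,2-dimethyl-5-(3-methylbut-2-enyl)-2H-chromene-6-carbaldehyde
Product: 9 6-ethynyl-8-(methoxymethoxy)-2,2-dimethyl-5-(3-methylbut-2-enyl)-2H-chromene
Conditions: dimethyl (1-diazo-2-oxopropyl)phosphonate, K2CO3, MeOH, rt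
Reagents that add atoms: dimethyl (1-diazo-2-oxopropyl)phosphonate, CC(=O)C(=[N+]=[N-])P(=O)(OC)OC
Why: Ohira–Bestmann (Seyferth–Gilbert) homologation of a non-enolisable aryl aldehyde; the carbonate/methanol medium leaves the MOM ether, prenyl group and chromene untouched.

Step 6
Reactants: 9 6-ethynyl-8-(methoxymethoxy)-2,2-dimethyl-5-(3-methylbut-2-enyl)-2H-chromene
Product: 11 methyl 3-[8-(methoxymethoxy)-2,2-dimethyl-5-(3-methylbut-2-enyl)-2H-chromen-6-yl]prop-2-ynoate, via lithium acetylide 10 (not isolated)
Conditions: n-BuLi, THF, −78 °C; ClCO2Me, −78 °C to rt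
Reagents that add atoms: methyl chloroformate, COC(=O)Cl
Why: Deprotonation of the terminal alkyne is much faster than ortho-lithiation next to the MOM ether at −78 °C, and C-acylation of acetylide 10 with the chloroformate gives the ynoate whose ester carbon becomes C4.

Step 7
Reactants: 12 phloroglucinol (benzene-1,3,5-triol)
Product: 13 3,5-bis(methoxymethoxy)phenol
Conditions: MOMCl (2 equiv), i-Pr2NEt, DMF, 0 °C to rt
Reagents that add atoms: chloromethyl methyl ether, COCCl
Why: Williamson-type MOM etherification of a threefold-symmetric triol; the three hydroxyls are equivalent, so there is one bis-ether only, and the mono- and tris-ethers formed beside it can be separated and recycled.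

Step 8
Reactants: 13 3,5-bis(methoxymethoxy)phenol; 14 1-bromo-3-methylbut-2-ene
Product: 15 1,3-bis(methoxymethoxy)-5-[(3-methylbut-2-enyl)oxy]benzene
Conditions: K2CO3, acetone, reflux
Reagents that add atoms: none
Why: Williamson O-prenylation by SN2 at the primary allylic bromide; with two of the three oxygens capped and a carbonate base in acetone, O-alkylation should dominate over C-alkylation.

Step 9
Reactants: 15 1,3-bis(methoxymethoxy)-5-[(3-methylbut-2-enyl)oxy]benzene
Product: 17 3,5-bis(methoxymethoxy)-2-(2-methylbut-3-en-2-yl)phenol, via cyclohexadienone 16 (not isolated)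
Conditions: PhNEt2, 190 °C
Reagents that add atoms: none
Why: Aromatic Claisen rearrangement; the two ortho carbons of the symmetric ether are equivalent, the [3,3] shift inverts the allyl unit so that its tertiary carbon bonds to the ring, and dienone 16 tautomerises to the phenol, the basic solvent holding back acid-catalysed cyclisation of the product.

Step 10
Reactants: 11 methyl 3-[8-(methoxymethoxy)-2,2-dimethyl-5-(3-methylbut-2-enyl)-2H-chromen-6-yl]prop-2-ynoate; 17 3,5-bis(methoxymethoxy)-2-(2-methylbut-3-en-2-yl)phenol
Product: 18 methyl (Z)-3-[3,5-bis(methoxymethoxy)-2-(2-methylbut-3-en-2-yl)phenoxy]-3-[8-(methoxymethoxy)-2,2-dimethyl-5-(3-methylbut-2-enyl)-2H-chromen-6-yl]prop-2-enoate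
Conditions: Cs2CO3 (cat.), DMF, 60 °C
Reagents that add atoms: none
Why: Base-catalysed oxa-Michael addition of a phenoxide to the β-carbon of an arylpropiolate; protonation of the vinyl anion trans to the entering oxygen (anti addition) should place aryloxy and ester cis, the Z geometry the ring closure needs, and the linear alkyne keeps the approach of the hindered phenoxide open.

Step 11
Reactants: 18 methyl (Z)-3-[3,5-bis(methoxymethoxy)-2-(2-methylbut-3-en-2-yl)phenoxy]-3-[8-(methoxymethoxy)-2,2-dimethyl-5-(3-methylbut-2-enyl)-2H-chromen-6-yl]prop-2-enoate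
Product: 19 (Z)-3-[3,5-bis(methoxymethoxy)-2-(2-methylbut-3-en-2-yl)phenoxy]-3-[8-(methoxymethoxy)-2,2-dimethyl-5-(3-methylbut-2-enyl)-2H-chromen-6-yl]prop-2-enoic acid
Conditions: LiOH·H2O, THF/MeOH/H2O, 40 °C; then 1 M HCl to pH 4, 0 °C
Reagents that add atoms: lithium hydroxide, [Li+].[OH-]
Why: Saponification; hydroxide attacks the ester carbonyl and not the crowded β-carbon, and brief cold acidification to pH 4 frees the acid without touching the MOM ethers.

Step 12
Reactants: 19 (Z)-3-[3,5-bis(methoxymethoxy)-2-(2-methylbut-3-en-2-yl)phenoxy]-3-[8-(methoxymethoxy)-2,2-dimethyl-5-(3-methylbut-2-enyl)-2H-chromen-6-yl]prop-2-enoic acid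
Product: 21 5,7-bis(methoxymethoxy)-2-[8-(methoxymethoxy)-2,2-dimethyl-5-(3-methylbut-2-enyl)-2H-chromen-6-yl]-8-(2-methylbut-3-en-2-yl)chromen-4-one, via mixed trifluoroacetic anhydride 20 (not isolated)
Conditions: (CF3CO)2O (1.2 equiv), 2,6-di-tert-butyl-4-methylpyridine, CH2Cl2, 0 °C to rt
Reagents that add atoms: none
Why: The acid exchanges with trifluoroacetic anhydride to the mixed anhydride 20, an acylium-like electrophile that the Z geometry holds over ring A; the free ortho carbon of the aryloxy ring attacks the acyl carbon, the Wheland intermediate loses its proton to the pyridine buffer and trifluoroacetate departs. The closest known reaction type is the Friedel–Crafts closure of 3-aryloxycinnamic acids to flavones (Ruhemann-type synthesis), together with anhydride-mediated cyclisations of aryloxy acids to chromanones and xanthones. Ring C closes as a six-membered ring by C4–C4a bond formation, exo with respect to the acyl C=O (6-exo-trig). No stereocentre is formed, and the enol ether geometry disappears into the pyranone. The step needs site selectivity on ring A: the other ortho carbon carries the quaternary tert-allyl group and the para carbon cannot reach the acyl group, so only the carbon that becomes C4a, ortho or para to all three ring oxygens, can close a ring. It also needs selectivity against ring B, which the Z geometry from step 10 secures by keeping the acyl group away from the free ring B carbon and so shutting off indenone formation. The hindered pyridine and low temperature are chosen so that the two equivalents of trifluoroacetic acid released do not cleave MOM ethers or protonate the prenyl and chromene alkenes.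

Step 13
Reactants: 21 5,7-bis(methoxymethoxy)-2-[8-(methoxymethoxy)-2,2-dimethyl-5-(3-methylbut-2-enyl)-2H-chromen-6-yl]-8-(2-methylbut-3-en-2-yl)chromen-4-one
Product: 24 3-hydroxy-5,7-bis(methoxymethoxy)-2-[8-(methoxymethoxy)-2,2-dimethyl-5-(3-methylbut-2-enyl)-2H-chromen-6-yl]-8-(2-methylbut-3-en-2-yl)chromen-4-one, via 3-lithioflavone 22 (not isolated), via dimethyl boronate 23 (not isolated)
Conditions: LiN(i-Pr)2, THF, −78 °C; B(OMe)3, −78 to 0 °C; AcOH, 30% H2O2, 0 °C
Reagents that add atoms: hydrogen peroxide, OO
Why: Carbonyl-directed lithiation of the flavone at C3, borate trapping and boronate oxidation (1,2-shift of C3 from boron to oxygen); peroxide under these conditions should not epoxidise the isolated alkenes, which a peracid or dioxirane would.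

Step 14
Reactants: 24 3-hydroxy-5,7-bis(methoxymethoxy)-2-[8-(methoxymethoxy)-2,2-dimethyl-5-(3-methylbut-2-enyl)-2H-chromen-6-yl]-8-(2-methylbut-3-en-2-yl)chromen-4-one
Product: 25 broussoflavonol D, 3,5,7-trihydroxy-2-[8-hydroxy-2,2-dimethyl-5-(3-methylbut-2-enyl)-2H-chromen-6-yl]-8-(2-methylbut-3-en-2-yl)chromen-4-one
Conditions: HCl (1 M), MeOH/THF, 40 °C
Reagents that add atoms: none
Why: Acid-catalysed acetal exchange of three aryl MOM ethers with methanol; the ethers on O5 and O7 are activated by the carbonyl group, so dilute acid and mild warming should suffice and spare the tert-allyl, prenyl and chromene groups.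

## Compound list

1 | 2-bromo-4,5-dihydroxybenzaldehyde | O=Cc1cc(O)c(O)cc1Br | starting material
2 | 3-chloro-3-methylbut-1-yne | C#CC(C)(C)Cl | starting material
3 | 2-bromo-5-hydroxy-4-[(2-methylbut-3-yn-2-yl)oxy]benzaldehyde | O=Cc1cc(O)c(OC(C)(C)C#C)cc1Br | intermediate
4 | 2-bromo-5-(methoxymethoxy)-4-[(2-methylbut-3-yn-2-yl)oxy]benzaldehyde | O=Cc1cc(OCOC)c(OC(C)(C)C#C)cc1Br | intermediate
5 | 2-bromo-4-hydroxy-5-(methoxymethoxy)-3-(3-methylbuta-1,2-dien-1-yl)benzaldehyde | O=Cc1cc(OCOC)c(O)c(C=C=C(C)C)c1Br | intermediate (not isolated)
6 | 5-bromo-8-(methoxymethoxy)-2,2-dimethyl-2H-chromene-6-carbaldehyde | O=Cc1cc(OCOC)c2OC(C)(C)C=Cc2c1Br | intermediate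
7 | tributyl(3-methylbut-2-enyl)stannane | CCCC[Sn](CCCC)(CCCC)CC=C(C)C | starting material
8 | 8-(methoxymethoxy)-2,2-dimethyl-5-(3-methylbut-2-enyl)-2H-chromene-6-carbaldehyde | O=Cc1cc(OCOC)c2OC(C)(C)C=Cc2c1CC=C(C)C | intermediate
9 | 6-ethynyl-8-(methoxymethoxy)-2,2-dimethyl-5-(3-methylbut-2-enyl)-2H-chromene | C#Cc1cc(OCOC)c2OC(C)(C)C=Cc2c1CC=C(C)C | intermediate
10 | {[8-(methoxymethoxy)-2,2-dimethyl-5-(3-methylbut-2-enyl)-2H-chromen-6-yl]ethynyl}lithium | [Li]C#Cc1cc(OCOC)c2OC(C)(C)C=Cc2c1CC=C(C)C | intermediate (not isolated)
11 | methyl 3-[8-(methoxymethoxy)-2,2-dimethyl-5-(3-methylbut-2-enyl)-2H-chromen-6-yl]prop-2-ynoate | COC(=O)C#Cc1cc(OCOC)c2OC(C)(C)C=Cc2c1CC=C(C)C | intermediate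
12 | phloroglucinol (benzene-1,3,5-triol) | Oc1cc(O)cc(O)c1 | starting material
13 | 3,5-bis(methoxymethoxy)phenol | COCOc1cc(O)cc(OCOC)c1 | intermediate
14 | 1-bromo-3-methylbut-2-ene (prenyl bromide) | CC(C)=CCBr | starting material
15 | 1,3-bis(methoxymethoxy)-5-[(3-methylbut-2-enyl)oxy]benzene | COCOc1cc(OCC=C(C)C)cc(OCOC)c1 | intermediate
16 | 3,5-bis(methoxymethoxy)-6-(2-methylbut-3-en-2-yl)cyclohexa-2,4-dien-1-one (racemic) | O=C1C=C(OCOC)C=C(OCOC)C1C(C)(C)C=C | intermediate (not isolated)
17 | 3,5-bis(methoxymethoxy)-2-(2-methylbut-3-en-2-yl)phenol | C=CC(C)(C)c1c(O)cc(OCOC)cc1OCOC | intermediate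
18 | methyl (Z)-3-[3,5-bis(methoxymethoxy)-2-(2-methylbut-3-en-2-yl)phenoxy]-3-[8-(methoxymethoxy)-2,2-dimethyl-5-(3-methylbut-2-enyl)-2H-chromen-6-yl]prop-2-enoate | COC(=O)/C=C(\Oc1cc(OCOC)cc(OCOC)c1C(C)(C)C=C)c1cc(OCOC)c2OC(C)(C)C=Cc2c1CC=C(C)C | intermediate
19 | (Z)-3-[3,5-bis(methoxymethoxy)-2-(2-methylbut-3-en-2-yl)phenoxy]-3-[8-(methoxymethoxy)-2,2-dimethyl-5-(3-methylbut-2-enyl)-2H-chromen-6-yl]prop-2-enoic acid | OC(=O)/C=C(\Oc1cc(OCOC)cc(OCOC)c1C(C)(C)C=C)c1cc(OCOC)c2OC(C)(C)C=Cc2c1CC=C(C)C | intermediate
20 | (Z)-3-[3,5-bis(methoxymethoxy)-2-(2-methylbut-3-en-2-yl)phenoxy]-3-[8-(methoxymethoxy)-2,2-dimethyl-5-(3-methylbut-2-enyl)-2H-chromen-6-yl]prop-2-enoic trifluoroacetic anhydride | FC(F)(F)C(=O)OC(=O)/C=C(\Oc1cc(OCOC)cc(OCOC)c1C(C)(C)C=C)c1cc(OCOC)c2OC(C)(C)C=Cc2c1CC=C(C)C | intermediate (not isolated)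
21 | 5,7-bis(methoxymethoxy)-2-[8-(methoxymethoxy)-2,2-dimethyl-5-(3-methylbut-2-enyl)-2H-chromen-6-yl]-8-(2-methylbut-3-en-2-yl)chromen-4-one | C=CC(C)(C)c1c(OCOC)cc(OCOC)c2c(=O)cc(-c3cc(OCOC)c4OC(C)(C)C=Cc4c3CC=C(C)C)oc12 | intermediate
22 | {5,7-bis(methoxymethoxy)-2-[8-(methoxymethoxy)-2,2-dimethyl-5-(3-methylbut-2-enyl)-2H-chromen-6-yl]-8-(2-methylbut-3-en-2-yl)-4-oxochromen-3-yl}lithium | C=CC(C)(C)c1c(OCOC)cc(OCOC)c2c(=O)c([Li])c(-c3cc(OCOC)c4OC(C)(C)C=Cc4c3CC=C(C)C)oc12 | intermediate (not isolated)
23 | dimethyl {5,7-bis(methoxymethoxy)-2-[8-(methoxymethoxy)-2,2-dimethyl-5-(3-methylbut-2-enyl)-2H-chromen-6-yl]-8-(2-methylbut-3-en-2-yl)-4-oxochromen-3-yl}boronate | C=CC(C)(C)c1c(OCOC)cc(OCOC)c2c(=O)c(B(OC)OC)c(-c3cc(OCOC)c4OC(C)(C)C=Cc4c3CC=C(C)C)oc12 | intermediate (not isolated)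
24 | 3-hydroxy-5,7-bis(methoxymethoxy)-2-[8-(methoxymethoxy)-2,2-dimethyl-5-(3-methylbut-2-enyl)-2H-chromen-6-yl]-8-(2-methylbut-3-en-2-yl)chromen-4-one | C=CC(C)(C)c1c(OCOC)cc(OCOC)c2c(=O)c(O)c(-c3cc(OCOC)c4OC(C)(C)C=Cc4c3CC=C(C)C)oc12 | intermediate
25 | broussoflavonol D, 3,5,7-trihydroxy-2-[8-hydroxy-2,2-dimethyl-5-(3-methylbut-2-enyl)-2H-chromen-6-yl]-8-(2-methylbut-3-en-2-yl)chromen-4-one | C=CC(C)(C)c1c(O)cc(O)c2c(=O)c(O)c(-c3cc(O)c4c(c3CC=C(C)C)C=CC(C)(C)O4)oc12 | target

## Step count and least certain steps

Total step count: 14. Longest linear sequence: 11 steps (steps 1 to 6 and 10 to 14, from 1). The ring A branch (steps 7 to 9) is three steps long and joins at step 10.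

**Step 12 (key step).** Three processes could defeat it.
- Under full buffering the ring closure may stall, because the vinylogous carbonate carbonyl of 20 is a weak electrophile.
- If the acidity is raised to help it, MOM ethers may be lost or the prenyl alkene protonated.
- Excess anhydride may trifluoroacetylate ring A at the carbon between the two MOM ethers.

The fallback sets out from 17 and 9, returns at 21, and closes ring C at O1–C2 instead. Magnesium-mediated ortho-formylation of 17 (MgCl2, Et3N, paraformaldehyde) can only reach the one free ortho carbon and should give 2-hydroxy-4,6-bis(methoxymethoxy)-3-(2-methylbut-3-en-2-yl)benzaldehyde F1. Addition of acetylide 10 (from 9 and n-BuLi) to the sodium phenoxide of that aldehyde should give the racemic propargylic alcohol 1-[2-hydroxy-4,6-bis(methoxymethoxy)-3-(2-methylbut-3-en-2-yl)phenyl]-3-[8-(methoxymethoxy)-2,2-dimethyl-5-(3-methylbut-2-enyl)-2H-chromen-6-yl]prop-2-yn-1-ol F2. MnO2 oxidation then gives the ynone 1-[2-hydroxy-4,6-bis(methoxymethoxy)-3-(2-methylbut-3-en-2-yl)phenyl]-3-[8-(methoxymethoxy)-2,2-dimethyl-5-(3-methylbut-2-enyl)-2H-chromen-6-yl]prop-2-yn-1-one F3. A secondary amine (Et2NH, EtOH) closes it by 6-endo attack of the phenol oxygen to 21.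

**Step 10.** Three processes could defeat it.
- O-attack of the phenoxide may be slow, because the oxygen sits next to a quaternary carbon.
- Prolonged heating with base may erode the Z geometry towards the isomer with aryl and ester cis, which cannot close ring C.
- The electron-rich phenoxide may attack through carbon.

The fallback sets out from 8 and 17 and returns at 18. Roskamp homologation of 8 (methyl diazoacetate, SnCl2 cat.) should give the β-keto ester methyl 3-[8-(methoxymethoxy)-2,2-dimethyl-5-(3-methylbut-2-enyl)-2H-chromen-6-yl]-3-oxopropanoate F4. Chelation-controlled triflation (Tf2O, LiOTf, Et3N) then gives the enol triflate methyl (Z)-3-[8-(methoxymethoxy)-2,2-dimethyl-5-(3-methylbut-2-enyl)-2H-chromen-6-yl]-3-(trifluoromethylsulfonyloxy)prop-2-enoate F5. Palladium-catalysed C–O coupling with 17 (Pd2(dba)3, a di-tert-butyl biaryl phosphine, K3PO4, toluene) replaces the triflate with retention and gives 18 with the geometry fixed by the triflate.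

**Step 13.** Three processes could defeat it.
- Deprotonation may compete at the benzylic CH2 of the prenyl group, which is conjugated through ring B with the pyranone.
- Deprotonation may compete at the ring A carbon between the two MOM ethers.
- The 3-lithio species 22 may open ring C by β-elimination of the phenoxide before boron trapping.

The fallback sets out from 21, returns at 25, and uses no strong base. A hypervalent iodine α-hydroxylation (PhI(OAc)2, a trivalent iodine reagent, with KOH in MeOH) adds methoxide to C2 and oxidises the resulting enolate. It should give 3-hydroxy-2,4,4-trimethoxy-5,7-bis(methoxymethoxy)-2-[8-(methoxymethoxy)-2,2-dimethyl-5-(3-methylbut-2-enyl)-2H-chromen-6-yl]-8-(2-methylbut-3-en-2-yl)chromane F6 (racemic). Dilute HCl in methanol then cleaves the acetal, eliminates methanol across C2–C3 and removes the MOM ethers in one operation, giving 25 and bypassing 24.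

**Step 14.** Three processes could defeat it.
- The freed 7-OH may cyclise onto the vinyl group of the tert-allyl substituent.
- Ipso protonation at C8 may lead to loss or 1,3-shift of the tert-allyl group.
- Methanol may add to the prenyl alkene if the slowest acetal, the one on ring B, forces longer exposure.

The fallback sets out from 24, returns at 25, and avoids protic acid. Silyl triflate activation buffered by 2,2'-bipyridyl (TMSOTf, 2,2'-bipyridyl, CH2Cl2, 0 °C) converts aryl MOM ethers into aryl silyl ethers. It should give 3,5,7-tris(trimethylsilyloxy)-2-[2,2-dimethyl-5-(3-methylbut-2-enyl)-8-(trimethylsilyloxy)-2H-chromen-6-yl]-8-(2-methylbut-3-en-2-yl)chromen-4-one F7. Methanolysis (K2CO3, MeOH, 0 °C) then gives 25.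

**Step 9.** Three processes could defeat it.
- At the temperature of the rearrangement, the product phenol may cyclise onto its own vinyl group.
- The ether may cleave with loss of the prenyl unit.
- The tert-allyl group may migrate further.

The fallback sets out from 15, returns at 17, and traps the phenol as it forms. Heating 15 with Ac2O and NaOAc in PhNEt2 should give 3,5-bis(methoxymethoxy)-2-(2-methylbut-3-en-2-yl)phenyl acetate F8, which cannot cyclise. K2CO3 in MeOH at rt then frees 17.

## Further compounds

F1 | step 12 | 2-hydroxy-4,6-bis(methoxymethoxy)-3-(2-methylbut-3-en-2-yl)benzaldehyde | O=Cc1c(O)c(C(C)(C)C=C)c(OCOC)cc1OCOC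
F2 | step 12 | 1-[2-hydroxy-4,6-bis(methoxymethoxy)-3-(2-methylbut-3-en-2-yl)phenyl]-3-[8-(methoxymethoxy)-2,2-dimethyl-5-(3-methylbut-2-enyl)-2H-chromen-6-yl]prop-2-yn-1-ol (racemic) | OC(C#Cc1cc(OCOC)c2OC(C)(C)C=Cc2c1CC=C(C)C)c1c(O)c(C(C)(C)C=C)c(OCOC)cc1OCOC
F3 | step 12 | 1-[2-hydroxy-4,6-bis(methoxymethoxy)-3-(2-methylbut-3-en-2-yl)phenyl]-3-[8-(methoxymethoxy)-2,2-dimethyl-5-(3-methylbut-2-enyl)-2H-chromen-6-yl]prop-2-yn-1-one | O=C(C#Cc1cc(OCOC)c2OC(C)(C)C=Cc2c1CC=C(C)C)c1c(O)c(C(C)(C)C=C)c(OCOC)cc1OCOC
F4 | step 10 | methyl 3-[8-(methoxymethoxy)-2,2-dimethyl-5-(3-methylbut-2-enyl)-2H-chromen-6-yl]-3-oxopropanoate | COC(=O)CC(=O)c1cc(OCOC)c2OC(C)(C)C=Cc2c1CC=C(C)C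
F5 | step 10 | methyl (Z)-3-[8-(methoxymethoxy)-2,2-dimethyl-5-(3-methylbut-2-enyl)-2H-chromen-6-yl]-3-(trifluoromethylsulfonyloxy)prop-2-enoate | COC(=O)/C=C(\OS(=O)(=O)C(F)(F)F)c1cc(OCOC)c2OC(C)(C)C=Cc2c1CC=C(C)C
F6 | step 13 | 3-hydroxy-2,4,4-trimethoxy-5,7-bis(methoxymethoxy)-2-[8-(methoxymethoxy)-2,2-dimethyl-5-(3-methylbut-2-enyl)-2H-chromen-6-yl]-8-(2-methylbut-3-en-2-yl)chromane (racemic, relative configuration left open) | C=CC(C)(C)c1c(OCOC)cc(OCOC)c2c1OC(OC)(c1cc(OCOC)c3OC(C)(C)C=Cc3c1CC=C(C)C)C(O)C2(OC)OC
F7 | step 14 | 3,5,7-tris(trimethylsilyloxy)-2-[2,2-dimethyl-5-(3-methylbut-2-enyl)-8-(trimethylsilyloxy)-2H-chromen-6-yl]-8-(2-methylbut-3-en-2-yl)chromen-4-one | C=CC(C)(C)c1c(O[Si](C)(C)C)cc(O[Si](C)(C)C)c2c(=O)c(O[Si](C)(C)C)c(-c3cc(O[Si](C)(C)C)c4OC(C)(C)C=Cc4c3CC=C(C)C)oc12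
F8 | step 9 | 3,5-bis(methoxymethoxy)-2-(2-methylbut-3-en-2-yl)phenyl acetate | CC(=O)Oc1cc(OCOC)cc(OCOC)c1C(C)(C)C=C
A1 | alternative 1 | 3-(prop-2-enyloxy)cyclobut-2-en-1-one | O=C1C=C(OCC=C)C1
A2 | alternative 1 | (3,3-dimethylpent-4-en-1-ynyloxy)tri(propan-2-yl)silane | C=CC(C)(C)C#CO[Si](C(C)C)(C(C)C)C(C)C
A3 | alternative 1 | 2-(2-methylbut-3-en-2-yl)-5-(prop-2-enyloxy)-3-[tri(propan-2-yl)silyloxy]phenol | C=CC(C)(C)c1c(O)cc(OCC=C)cc1O[Si](C(C)C)(C(C)C)C(C)C
A4 | alternative 2 | 3,5,7-tris(methoxymethoxy)-2-[5-(methoxymethoxy)-4-(2-methylbut-3-yn-2-yloxy)-2-(3-methylbut-2-enyl)phenyl]-8-(2-methylbut-3-en-2-yl)chromen-4-one | C=CC(C)(C)c1c(OCOC)cc(OCOC)c2c(=O)c(OCOC)c(-c3cc(OCOC)c(OC(C)(C)C#C)cc3CC=C(C)C)oc12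
A5 | alternative 2 | 3,5,7-tris(methoxymethoxy)-2-[8-(methoxymethoxy)-2,2-dimethyl-5-(3-methylbut-2-enyl)-2H-chromen-6-yl]-8-(2-methylbut-3-en-2-yl)chromen-4-one | C=CC(C)(C)c1c(OCOC)cc(OCOC)c2c(=O)c(OCOC)c(-c3cc(OCOC)c4OC(C)(C)C=Cc4c3CC=C(C)C)oc12
A6 | alternative 3 | 1-[2-fluoro-6-(methoxymethoxy)-4-(3-methylbut-2-enyloxy)phenyl]-2-(methoxymethoxy)-3-[8-(methoxymethoxy)-2,2-dimethyl-5-(3-methylbut-2-enyl)-2H-chromen-6-yl]propane-1,3-dione (racemic) | COCOC(C(=O)c1c(F)cc(OCC=C(C)C)cc1OCOC)C(=O)c1cc(OCOC)c2OC(C)(C)C=Cc2c1CC=C(C)C
A7 | alternative 3 | 3,5-bis(methoxymethoxy)-2-[8-(methoxymethoxy)-2,2-dimethyl-5-(3-methylbut-2-enyl)-2H-chromen-6-yl]-7-(3-methylbut-2-enyloxy)chromen-4-one | COCOc1cc(OCC=C(C)C)cc2oc(-c3cc(OCOC)c4OC(C)(C)C=Cc4c3CC=C(C)C)c(OCOC)c(=O)c12
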